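**Remark on numbering and abbreviations:** all intermediates keep the atom numbers of the target (ring C1–C10; lactone carbons C11–C13 on C7/O6; ester carbon C14 on C10; methyl C15 on C4). "Ring-cis" is used for C9=C10 and C1=C10 when the two ring neighbours are cis, although the CIP descriptor is E. TBS = tert-butyldimethylsilyl, TES = triethylsilyl, EpAng = (2S,3S)-2,3-dimethyloxirane-2-carbonyl, Ox = (2R,3S)-3-{(1S)-1-[(tert-butyldimethylsilyl)oxy]prop-2-en-1-yl}-3-methyloxiran-2-yl.

**Assumption:** C3 is carried as a TBS ether instead of a triethylsilyl ether, because the silyl group has to survive the acetonide cleavage of step 12; the key step is not affected.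

## Analysis of the target

Compound 36 is a germacranolide: a ten-membered carbocycle (C1–C10) trans-fused at C6–C7 to an α-methylene-γ-butyrolactone (O6, C11–C13). The ring carries eight contiguous stereocentres, C2 to C9 (2R,3R,4S,5R,6S,7R,8S,9S), and two more sit in the (2S,3S)-2,3-epoxy-2-methylbutanoate on O8. C2–C3 is a cis-disubstituted epoxide and C4–C5 a trisubstituted epoxide of E-olefin origin. In the extended chain the two epoxides are anti across C3–C4, O6 is syn to the C5 epoxide oxygen and anti to O8, and O8 and O9 are syn. Sensitive groups are the exo-methylene lactone (Michael acceptor), the allylic 2,3-epoxide conjugated through C1=C10 with the C14 ester, the C9 acetate next to a migratable C8 ester, and three acid-labile epoxides. The difficulty is the strained medium ring in which seven of ten carbons bear oxygen, next to a ring-cis trisubstituted enoate, so that late undirected oxidations of the macrocycle are not an option. The feature used here is that O9 and O2 flank the ring-cis C1=C10 bond on the same face: C9(O)–C10=C1–C2(O) is a cis-2-ene-1,4-diol, the reduction product of a 3,6-dihydro-1,2-dioxine ring, and that ring is the adduct of dioxygen with the ring diene C9=C10–C1=C2.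

## Retrosynthetic reasoning

**36 ⇒ 35 ⇒ 34.** The acetate is removed and the C3–O bond of the 2,3-epoxide is cut. Forward, the C2 oxygen of 34 displaces a C3 mesylate with inversion, so C3 must arrive with the opposite configuration; acetylation of O9 in 35 ends the route. C3–O is cut rather than C2–O because O2 has a defined origin together with O9.

**34 ⇒ 33 ⇒ 32 ⇒ 31.** The two hydroxyls of 34 are joined as the peroxide of 33. Forward, the O–O bridge protects both oxygens while the silyl ether of 31 is exchanged for the mesylate (through 32), and is reduced only afterwards under neutral conditions.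

**31 ⇒ 30 (key disconnection).** Both C–O bonds, C9–O and C2–O, are cut at once, leading back to the ring diene 30. Forward, a [4+2] photooxygenation must form two C–O bonds, the dioxine ring and two stereocentres on one face of the diene. No other disconnection gives both oxygens with their mutual configuration in one step.

**30 ⇒ 29.** The C1=C2 bond is cut. Forward, ring-closing metathesis of two terminal vinyl groups closes the ten-membered ring; this bond is chosen because both partners are unhindered monosubstituted olefins and the ring-cis C9=C10 geometry is already fixed.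

**29 ⇒ 28 ⇒ 24 + 27.** The C10–C1 bond is cut (Stille vinylation of the α-bromo enoate 28, with retention) and then C9=C10 (Wittig reaction of aldehyde 24 with the bromo ylide 27, made from 25 through 26). The order bromo-olefination then coupling fixes C8 cis to C1, which a direct olefination with a vinyl-substituted reagent would not secure.

**24 ⇒ 23 ⇒ 17 + 21.** The C8 ester bond is cut. The epoxy acid 21 is made separately (18 → 19 → 20 → 21) by Sharpless epoxidation, so that its two stereocentres are reagent-controlled and no angelate has to be epoxidized on the substrate; it is attached through the mixed anhydride 22.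

**17 ⇒ 16 ⇒ 15.** Protecting-group adjustment: the C8/C9 glycol comes from the acetonide of 15, and only its primary hydroxyl is silylated.

**15 ⇒ 14 ⇒ 13 ⇒ 12 ⇒ 7 + 11.** The lactone C12–O6 bond and then the C6–C7 bond are cut. Forward, a Barbier allylation joins the epoxy aldehyde 7 and the allylic bromide 11 and sets C6 and C7. The reaction naturally gives the cis-lactone series, so C6 is inverted afterwards (Mitsunobu, 12 → 13) and the lactone then closes with retention through 14.

**7 ⇒ 6 ⇒ 5 ⇒ 4 ⇒ 3 ⇒ 2 ⇒ 1, and 11 ⇒ 10 ⇒ 8 + 9.** The 4,5-epoxide is cut back to the E-allylic alcohol 5 (Sharpless epoxidation), whose C3 carbinol comes from vinyl addition to 1 and enzymatic resolution. The bromide 11 is the rearranged Morita–Baylis–Hillman adduct of 8 and 9, which brings C8 from the chiral pool.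

## Alternatives that were turned down

**Alternative 1:** The ring is traced back by reconnecting C4 and C9 across it, so that a trans-fused six-six bicycle with a C9 tertiary hydroxyl and a C5 sulfonate is the substrate. The forward key step is a base-triggered Grob fragmentation that breaks C4–C9, forms the C9 ketone and the E C4=C5 bond, and releases the trienone A1.
- For it: no medium-ring closure is needed, the 4E geometry follows stereospecifically from the anti-periplanar arrangement, and C6–C8 can be set on a rigid bicycle. On ring construction it is stronger than a metathesis closure.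
- Against it: A1 has none of the four epoxide stereocentres and no C9 carbinol. After fragmentation the route must still reduce the ketone face-selectively, epoxidize C4=C5 and the electron-poor C2=C3 bond on defined faces of a flexible ring, build the lactone and exchange the C8 ether for the ester. A1 is also a doubly activated alkylidene β-keto ester formed in strong alkoxide base, so conjugate addition and isomerization of the 2Z bond threaten.
- Comparison: the chosen plan concedes the easier ring formation, but it fixes the 4,5-epoxide before cyclization by reagent control and introduces O2 and O9 in one stereospecific event, so that only functional-group steps follow the ring closure.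

**Alternative 2:** The C2=C3 bond is cut. Forward, ring-closing metathesis joins a vinyl group on C1 of a preformed dienoate with a vinyl group on the C4 epoxide carbon and gives the 2,3-deoxy compound A2; one epoxidation of C2=C3 would then finish 36.
- For it: the C9 acetate and the C8 ester are in place before cyclization, no peroxide chemistry is needed, and the sequence after ring closure is one step against six here. On step economy after cyclization it is stronger.
- Against it: the olefin on C4 sits on a fully substituted epoxide carbon, which makes it a hindered, fragmentation-prone vinyl epoxide for a ruthenium carbene. The last step must epoxidize one double bond of a dienoate on one face with no directing group, beside an exo-methylene lactone, so the configuration of C2 and C3 would rest on macrocycle conformation alone.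
- Comparison: the chosen route takes C3 from a resolved carbinol and C2 from a cycloaddition whose face is governed by two reinforcing allylic centres; it pays with a longer endgame.

**Alternative 3:** A σ-bond is drawn between C2 and C5, giving a cis-fused cyclobutene on an eight-membered ring. Forward, thermal conrotatory opening breaks C2–C5, forms C2=C3 and C4=C5 and expands the ring to the trienolide A3.
- For it: the ring expansion avoids any macrocyclization and orbital symmetry delivers one cis and one trans double bond; in ring construction it is the most elegant of the four.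
- Against it: the eight-membered precursor with a fused cyclobutene and five stereocentres is a demanding target in itself, torquoselectivity must choose 2Z,4E over 2E,4Z, and the temperatures needed endanger the allylic acetate and the exo-methylene lactone. A3 is a conjugated trienoate in which both C2=C3 and C4=C5 still have to be epoxidized regio- and face-selectively without a directing group.
- Comparison: the chosen plan never has to distinguish three conjugated double bonds, because the 4,5-epoxide precedes the ring and the 2,3-epoxide is closed by substitution.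

Key step: step 23

## Route

Step 1
Reactants: 1 ethyl (2E)-3-methyl-4-oxobut-2-enoate
Product: 2 ethyl (2E)-4-hydroxy-3-methylhexa-2,5-dienoate (racemate)
Conditions: CH2=CHMgBr, THF, −78 °C; aq NH4Cl
Reagents that add atoms: vinylmagnesium bromide, C=C[Mg]Br
Why: Grignard 1,2-addition to the aldehyde is much faster than attack on the conjugated ester at low temperature; the C3 carbinol forms as a racemate that step 2 resolves.

Step 2
Reactants: 2 ethyl (2E)-4-hydroxy-3-methylhexa-2,5-dienoate (racemate)
Product: 3 ethyl (2E,4S)-4-hydroxy-3-methylhexa-2,5-dienoate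
Conditions: immobilized Candida antarctica lipase B, vinyl acetate, MTBE, 30 °C, run to just over half conversion
Reagents that add atoms: none
Why: Enzymatic kinetic resolution by enantioselective transesterification; the lipase should acylate the R alcohol, whose large 2-alkenyl and small vinyl groups fit its binding pockets, so that the S alcohol 3 (C3 of the target numbering) is recovered.

Step 3
Reactants: 3 ethyl (2E,4S)-4-hydroxy-3-methylhexa-2,5-dienoate
Product: 4 ethyl (2E,4S)-4-[(tert-butyldimethylsilyl)oxy]-3-methylhexa-2,5-dienoate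
Conditions: TBSCl, imidazole, DMF, rt
Reagents that add atoms: tert-butyldimethylsilyl chloride, CC(C)(C)[Si](C)(C)Cl
Why: Standard silylation of a secondary alcohol; TBS is chosen because it withstands the acetonide hydrolysis of step 12 and is removed by fluoride at the peroxide stage.

Step 4
Reactants: 4 ethyl (2E,4S)-4-[(tert-butyldimethylsilyl)oxy]-3-methylhexa-2,5-dienoate
Product: 5 (2E,4S)-4-[(tert-butyldimethylsilyl)oxy]-3-methylhexa-2,5-dien-1-ol
Conditions: iBu2AlH, CH2Cl2, −78 °C; Rochelle salt
Reagents that add atoms: none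
Why: DIBAL-H reduces the conjugated ester to the primary allylic alcohol (1,2-reduction) and leaves the silyl ether and both olefins untouched.

Step 5
Reactants: 5 (2E,4S)-4-[(tert-butyldimethylsilyl)oxy]-3-methylhexa-2,5-dien-1-ol
Product: 6 [(2R,3S)-3-{(1S)-1-[(tert-butyldimethylsilyl)oxy]prop-2-en-1-yl}-3-methyloxiran-2-yl]methanol
Conditions: Ti(OiPr)4, D-(−)-diethyl tartrate, t-BuOOH, 4 Å MS, CH2Cl2, −20 °C
Reagents that add atoms: tert-butyl hydroperoxide, CC(C)(C)OO
Why: Sharpless asymmetric epoxidation of a geraniol-type E-trisubstituted primary allylic alcohol is reagent-controlled; L-(+)-tartrate is taken to give the 2S,3S series with this olefin class, so the D-(−) ester should deliver the opposite face and set C4 (S) and C5 (R), while the vinyl group lacking an allylic hydroxyl is inert.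

Step 6
Reactants: 6 [(2R,3S)-3-{(1S)-1-[(tert-butyldimethylsilyl)oxy]prop-2-en-1-yl}-3-methyloxiran-2-yl]methanol
Product: 7 (2S,3S)-3-{(1S)-1-[(tert-butyldimethylsilyl)oxy]prop-2-en-1-yl}-3-methyloxirane-2-carbaldehyde
Conditions: Dess–Martin periodinane, NaHCO3, CH2Cl2, 0 °C to rt
Reagents that add atoms: none
Why: Buffered Dess–Martin oxidation gives the α,β-epoxy aldehyde without epoxide opening; only the CIP descriptor of C5 changes, not its configuration.

Step 7
Reactants: 8 (4R)-2,2-dimethyl-1,3-dioxolane-4-carbaldehyde; 9 ethyl prop-2-enoate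
Product: 10 ethyl 2-{[(4R)-2,2-dimethyl-1,3-dioxolan-4-yl](hydroxy)methyl}prop-2-enoate (both carbinol epimers)
Conditions: DABCO, 1,4-dioxane/H2O, rt
Reagents that add atoms: none
Why: Morita–Baylis–Hillman reaction; the new carbinol centre becomes sp2 in step 8, so its configuration is irrelevant, and the dioxolane centre (future C8) is taken unchanged from the chiral pool.

Step 8
Reactants: 10 ethyl 2-{[(4R)-2,2-dimethyl-1,3-dioxolan-4-yl](hydroxy)methyl}prop-2-enoate (both carbinol epimers)
Product: 11 ethyl (2Z)-2-(bromomethyl)-3-[(4S)-2,2-dimethyl-1,3-dioxolan-4-yl]prop-2-enoate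
Conditions: NBS, Me2S, CH2Cl2, 0 °C to rt
Reagents that add atoms: N-bromosuccinimide, O=C1CCC(=O)N1Br
Why: The alkoxysulfonium salt of the Baylis–Hillman alcohol is displaced by bromide in the SN2′ sense, which gives the more stable Z-2-(bromomethyl)enoate (dioxolane cis to CH2Br) under neutral conditions that spare the acetonide.

Step 9
Reactants: 7 (2S,3S)-3-{(1S)-1-[(tert-butyldimethylsilyl)oxy]prop-2-en-1-yl}-3-methyloxirane-2-carbaldehyde; 11 ethyl (2Z)-2-(bromomethyl)-3-[(4S)-2,2-dimethyl-1,3-dioxolan-4-yl]prop-2-enoate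
Product: 12 ethyl (3S,4R)-3-[(4S)-2,2-dimethyl-1,3-dioxolan-4-yl]-4-hydroxy-2-methylidene-4-Ox-butanoate
Conditions: In powder, THF/H2O, rt
Reagents that add atoms: none
Why: Indium-mediated Barbier allylation through a closed chair transition state at the γ-carbon: the Z bromide gives the adduct with O6 and the C8 branch syn (cis-lactone series), the aldehyde is attacked in the Felkin–Anh sense anti to the epoxide C–O bond (5,6-erythro), and the allyl unit reacts anti to the dioxolane C–C bond with its C–H turned inward (7,8-anti); the three preferences converge on 12 (6R,7S), whose C6 is deliberately opposite to the target and is inverted in step 10.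

Step 10
Reactants: 12 ethyl (3S,4R)-3-[(4S)-2,2-dimethyl-1,3-dioxolan-4-yl]-4-hydroxy-2-methylidene-4-Ox-butanoate
Product: 13 ethyl (3R,4S)-3-[(4S)-2,2-dimethyl-1,3-dioxolan-4-yl]-2-methylidene-4-[(4-nitrobenzoyl)oxy]-4-Ox-butanoate
Conditions: 4-O2NC6H4CO2H, PPh3, DIAD, toluene, 0 °C to rt
Reagents that add atoms: 4-nitrobenzoic acid, O=C(O)c1ccc(cc1)[N+](=O)[O-]
Why: Mitsunobu reaction with the acidic 4-nitrobenzoic acid, the usual choice for hindered secondary alcohols, replaces the C6 oxyphosphonium group by SN2 and inverts C6 to the S configuration of the target.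

Step 11
Reactants: 13 ethyl (3R,4S)-3-[(4S)-2,2-dimethyl-1,3-dioxolan-4-yl]-2-methylidene-4-[(4-nitrobenzoyl)oxy]-4-Ox-butanoate
Product: 15 (4R,5S)-4-[(4S)-2,2-dimethyl-1,3-dioxolan-4-yl]-3-methylidene-5-Ox-oxolan-2-one, via hydroxy acid 14 (not isolated)
Conditions: LiOH·H2O, THF/H2O, rt; aq HCl to pH 3, 0 °C; PPTS (cat.), CH2Cl2, rt
Reagents that add atoms: none
Why: Saponification cleaves both esters by acyl–oxygen fission, so C6 keeps its new configuration, and the γ-hydroxy acid 14 lactonizes with retention on mild acidification to the trans-fused α-methylene lactone with the 5,6-threo relationship; TBS ether, acetonide and epoxide tolerate LiOH and brief weak acid.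

Step 12
Reactants: 15 (4R,5S)-4-[(4S)-2,2-dimethyl-1,3-dioxolan-4-yl]-3-methylidene-5-Ox-oxolan-2-one
Product: 16 (4R,5S)-4-[(1S)-1,2-dihydroxyethyl]-3-methylidene-5-Ox-oxolan-2-one
Conditions: CuCl2·2H2O, MeCN, 0 °C to rt
Reagents that add atoms: none
Why: Mild Lewis-acid hydrolysis of a terminal isopropylidene acetal; the secondary TBS ether and the 4,5-epoxide, deactivated toward ionization by the oxygenated carbons on both sides, are expected to survive.

Step 13
Reactants: 16 (4R,5S)-4-[(1S)-1,2-dihydroxyethyl]-3-methylidene-5-Ox-oxolan-2-one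
Product: 17 (4R,5S)-4-{(1S)-1-hydroxy-2-[(triethylsilyl)oxy]ethyl}-3-methylidene-5-Ox-oxolan-2-one
Conditions: TESCl, imidazole, CH2Cl2, −40 °C
Reagents that add atoms: chlorotriethylsilane, CC[Si](Cl)(CC)CC
Why: Low-temperature silylation distinguishes the primary C9 hydroxyl from the hindered secondary C8 hydroxyl; the mild base should not provoke migration of the trans-fused lactone to O8.

Step 14
Reactants: 18 (2Z)-2-methylbut-2-enoic acid
Product: 19 (2Z)-2-methylbut-2-en-1-ol
Conditions: LiAlH4, Et2O, 0 °C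
Reagents that add atoms: none
Why: LiAlH4 reduces the α,β-unsaturated acid at the carboxyl group (1,2-reduction) with retention of the Z geometry.

Step 15
Reactants: 19 (2Z)-2-methylbut-2-en-1-ol
Product: 20 [(2R,3S)-2,3-dimethyloxiran-2-yl]methanol
Conditions: Ti(OiPr)4, D-(−)-diethyl tartrate, t-BuOOH, 4 Å MS, CH2Cl2, −20 °C
Reagents that add atoms: tert-butyl hydroperoxide, CC(C)(C)OO
Why: Sharpless asymmetric epoxidation of a Z-trisubstituted allylic alcohol; nerol-type substrates are taken to give the 2S,3R epoxy alcohol with L-(+)-tartrate, so the D-(−) ester should give the 2R,3S enantiomer needed here, with the olefin geometry transferred to the cis arrangement of CH2OH and the C3 methyl.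

Step 16
Reactants: 20 [(2R,3S)-2,3-dimethyloxiran-2-yl]methanol
Product: 21 (2S,3S)-2,3-dimethyloxirane-2-carboxylic acid
Conditions: RuCl3·xH2O (cat.), NaIO4, EtOAc/MeCN/H2O, 0 °C to rt
Reagents that add atoms: sodium periodate, [Na+].[O-]I(=O)(=O)=O
Why: Catalytic ruthenium tetroxide oxidizes the primary alcohol to the acid without opening the epoxide; the descriptor at C2 changes from R to S only because the carboxyl group outranks C3.

Step 17
Reactants: 17 (4R,5S)-4-{(1S)-1-hydroxy-2-[(triethylsilyl)oxy]ethyl}-3-methylidene-5-Ox-oxolan-2-one; 21 (2S,3S)-2,3-dimethyloxirane-2-carboxylic acid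
Product: 23 (1S)-1-[(2S,3R)-4-methylidene-5-oxo-2-Ox-oxolan-3-yl]-2-[(triethylsilyl)oxy]ethyl (2S,3S)-2,3-dimethyloxirane-2-carboxylate, via mixed anhydride 22 (not isolated)
Conditions: 2,4,6-Cl3C6H2COCl, Et3N, THF, rt; then 17, DMAP, toluene, rt
Reagents that add atoms: none
Why: Yamaguchi esterification: the mixed anhydride 22 transfers the hindered acyl group through its acylpyridinium salt to the secondary C8 hydroxyl; the acid has no enolizable stereocentre, so it cannot epimerize.

Step 18
Reactants: 23 (1S)-1-[(2S,3R)-4-methylidene-5-oxo-2-Ox-oxolan-3-yl]-2-[(triethylsilyl)oxy]ethyl (2S,3S)-2,3-dimethyloxirane-2-carboxylate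
Product: 24 (1S)-1-[(2S,3S)-4-methylidene-5-oxo-2-Ox-oxolan-3-yl]-2-oxoethyl (2S,3S)-2,3-dimethyloxirane-2-carboxylate
Conditions: (COCl)2, DMSO, CH2Cl2, −78 to −30 °C; Et3N, −78 to 0 °C
Reagents that add atoms: none
Why: Under Swern conditions the chlorosulfonium salt cleaves a primary triethylsilyl ether and oxidizes it directly to the aldehyde, while the secondary TBS ether stays; the low temperature limits epimerization of the α-acyloxy aldehyde, which is used at once.

Step 19
Reactants: 25 methyl (triphenyl-λ5-phosphanylidene)acetate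
Product: 27 methyl bromo(triphenyl-λ5-phosphanylidene)acetate, via phosphonium bromide 26 (not isolated)
Conditions: Br2, CH2Cl2, 0 °C; then aq NaOH
Reagents that add atoms: bromine, BrBr
Why: C-bromination of the stabilized ylide followed by deprotonation of the phosphonium salt 26 is the standard preparation of α-halo stabilized ylides.

Step 20
Reactants: 24 (1S)-1-[(2S,3S)-4-methylidene-5-oxo-2-Ox-oxolan-3-yl]-2-oxoethyl (2S,3S)-2,3-dimethyloxirane-2-carboxylate; 27 methyl bromo(triphenyl-λ5-phosphanylidene)acetate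
Product: 28 methyl (2Z,4S)-2-bromo-4-(EpAng-oxy)-4-[(2S,3R)-4-methylidene-5-oxo-2-Ox-oxolan-3-yl]but-2-enoate
Conditions: CH2Cl2, rt
Reagents that add atoms: none
Why: Wittig olefination with a stabilized ylide places the ester trans to the C8 chain, so bromine ends up cis to C8 (Z); the neutral conditions avoid epimerization at C8.

Step 21
Reactants: 28 methyl (2Z,4S)-2-bromo-4-(EpAng-oxy)-4-[(2S,3R)-4-methylidene-5-oxo-2-Ox-oxolan-3-yl]but-2-enoate
Product: 29 methyl (2E,4R)-2-ethenyl-4-(EpAng-oxy)-4-[(2S,3R)-4-methylidene-5-oxo-2-Ox-oxolan-3-yl]but-2-enoate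
Conditions: CH2=CHSnBu3, Pd2(dba)3 (cat.), AsPh3, CuI, DMF, rt to 40 °C
Reagents that add atoms: tributyl(vinyl)stannane, C=C[Sn](CCCC)(CCCC)CCCC
Why: Stille coupling of the α-bromo enoate proceeds with retention of olefin geometry and installs the C1 vinyl group cis to C8; the cis C9 substituent disfavours the s-cis form of the acyclic 2-substituted diene and thereby its Diels–Alder dimerization.

Step 22
Reactants: 29 methyl (2E,4R)-2-ethenyl-4-(EpAng-oxy)-4-[(2S,3R)-4-methylidene-5-oxo-2-Ox-oxolan-3-yl]but-2-enoate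
Product: 30 methyl (1Z,3S,4S,5R,6S,7R,8R,9E)-3-(TBS-oxy)-8-(EpAng-oxy)-4,5-epoxygermacra-1,9,11(13)-trien-12,6-olid-14-oate
Conditions: second-generation Grubbs catalyst, toluene, 80 °C, 1 mM, slow addition
Reagents that add atoms: none
Why: Ring-closing metathesis of the two terminal vinyl groups with loss of ethene, a closure used for ten-membered germacranolide rings; the trans-fused lactone, the epoxide and the ring-cis C9=C10 bond fold the chain, the diene-containing ten-membered ring is expected to prefer the cis C1=C2 bond, and the electron-poor exo-methylene and trisubstituted enoate are poor metathesis partners.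

Step 23
Reactants: 30 methyl (1Z,3S,4S,5R,6S,7R,8R,9E)-3-(TBS-oxy)-8-(EpAng-oxy)-4,5-epoxygermacra-1,9,11(13)-trien-12,6-olid-14-oate
Product: 31 methyl (1(10)E,2R,3S,4S,5R,6S,7S,8S,9S)-3-(TBS-oxy)-8-(EpAng-oxy)-4,5-epoxy-2,9-epidioxygermacra-1(10),11(13)-dien-12,6-olid-14-oate
Conditions: O2, tetraphenylporphyrin (cat.), visible light, CH2Cl2, −20 °C
Reagents that add atoms: dioxygen, O=O
Why: Singlet oxygen, generated by the porphyrin sensitizer, adds to the s-cis conformer of the C9=C10–C1=C2 diene in a concerted suprafacial [4+2] cycloaddition, the reaction known for cyclic 1,3-dienes and for 2,4-dienoates. The 3,6-dihydro-1,2-dioxine ring is closed by cycloaddition, both C–O bonds forming together at C9 and C2 while the double bond moves to C1=C10, where the six-membered ring holds it ring-cis. Because the addition is suprafacial, O9 and O2 are cis to each other, as the C9 acetate and the C2 epoxide oxygen are in 36. The face is decided by the two allylic stereocentres: in the reactive conformer the C3–C8 segment lies on one side of the diene, and at both C3 and C8 the hydrogen points into the diene cleft, the oxygen substituent lies near the diene plane pointing outward, and the ring bond (C3–C4, C8–C7) is anti to the incoming oxygen. With the 3S and 8R configurations of 30 both centres shield the same side, so oxygen should add to the open face and give the 2R,9S peroxide, each new C–O bond being syn to the neighbouring silyloxy or acyloxy group in the extended chain. Chemoselectivity rests on the electrophilic character of singlet oxygen: the exo-methylene lactone is electron-poor, epoxides and esters are inert, and the only allylic hydrogens of the diene (H3, H8) are geminal to oxygen and lie near the nodal plane, which disfavours the ene reaction. The diene is twisted and carries an ester, so prolonged irradiation at low temperature is planned.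

Step 24
Reactants: 31 methyl (1(10)E,2R,3S,4S,5R,6S,7S,8S,9S)-3-(TBS-oxy)-8-(EpAng-oxy)-4,5-epoxy-2,9-epidioxygermacra-1(10),11(13)-dien-12,6-olid-14-oate
Product: 32 methyl (1(10)E,2R,3S,4R,5R,6S,7S,8S,9S)-8-(EpAng-oxy)-4,5-epoxy-2,9-epidioxy-3-hydroxygermacra-1(10),11(13)-dien-12,6-olid-14-oate
Conditions: HF·pyridine, pyridine, THF, 0 °C to rt
Reagents that add atoms: none
Why: Pyridine-buffered HF removes the TBS ether under weakly acidic conditions that avoid base-induced Kornblum–DeLaMare cleavage of the dioxine and that the deactivated epoxides tolerate; the C4 descriptor changes by priority only.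

Step 25
Reactants: 32 methyl (1(10)E,2R,3S,4R,5R,6S,7S,8S,9S)-8-(EpAng-oxy)-4,5-epoxy-2,9-epidioxy-3-hydroxygermacra-1(10),11(13)-dien-12,6-olid-14-oate
Product: 33 methyl (1(10)E,2R,3S,4S,5R,6S,7S,8S,9S)-8-(EpAng-oxy)-4,5-epoxy-2,9-epidioxy-3-[(methanesulfonyl)oxy]germacra-1(10),11(13)-dien-12,6-olid-14-oate
Conditions: Ms2O, pyridine, CH2Cl2, 0 °C
Reagents that add atoms: methanesulfonic anhydride, CS(=O)(=O)OS(C)(=O)=O
Why: Sulfonylation of the only free hydroxyl with a weak base; C3 is no longer allylic, so the mesylate is stable, and the peroxide still masks O2 and O9.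

Step 26
Reactants: 33 methyl (1(10)E,2R,3S,4S,5R,6S,7S,8S,9S)-8-(EpAng-oxy)-4,5-epoxy-2,9-epidioxy-3-[(methanesulfonyl)oxy]germacra-1(10),11(13)-dien-12,6-olid-14-oate
Product: 34 methyl (1(10)E,2R,3S,4S,5R,6S,7R,8S,9S)-8-(EpAng-oxy)-4,5-epoxy-2,9-dihydroxy-3-[(methanesulfonyl)oxy]germacra-1(10),11(13)-dien-12,6-olid-14-oate
Conditions: thiourea, MeOH/CH2Cl2, rt
Reagents that add atoms: none
Why: Thiourea reduces the O–O bond of a 1,4-endoperoxide to the cis-2-ene-1,4-diol under neutral conditions; both C–O bonds are retained, so C2 and C9 keep their configuration, and epoxides, esters and the hindered mesylate should not react.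

Step 27
Reactants: 34 methyl (1(10)E,2R,3S,4S,5R,6S,7R,8S,9S)-8-(EpAng-oxy)-4,5-epoxy-2,9-dihydroxy-3-[(methanesulfonyl)oxy]germacra-1(10),11(13)-dien-12,6-olid-14-oate
Product: 35 methyl (1(10)E,2R,3R,4S,5R,6S,7R,8S,9S)-8-(EpAng-oxy)-2,3:4,5-diepoxy-9-hydroxygermacra-1(10),11(13)-dien-12,6-olid-14-oate
Conditions: DBU, CH2Cl2, 0 °C
Reagents that add atoms: none
Why: Intramolecular Williamson closure (3-exo-tet): the C2 alkoxide displaces the anti-periplanar C3 mesylate with inversion and gives the cis-2,3-epoxide (3R); a non-nucleophilic amidine in an aprotic solvent keeps the alkoxide concentration low, so that acyl migration from O8 to O9 and addition to the exo-methylene lactone should stay slower than the three-membered ring closure.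

Step 28
Reactants: 35 methyl (1(10)E,2R,3R,4S,5R,6S,7R,8S,9S)-8-(EpAng-oxy)-2,3:4,5-diepoxy-9-hydroxygermacra-1(10),11(13)-dien-12,6-olid-14-oate
Product: 36 methyl (1(10)E,2R,3R,4S,5R,6S,7R,8S,9S)-9-acetoxy-8-(EpAng-oxy)-2,3:4,5-diepoxygermacra-1(10),11(13)-dien-12,6-olid-14-oate
Conditions: Ac2O, pyridine, DMAP (cat.), CH2Cl2, 0 °C
Reagents that add atoms: acetic anhydride, CC(=O)OC(C)=O
Why: DMAP-catalysed acetylation of the remaining secondary allylic C9 hydroxyl completes the target without touching any stereocentre.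

## Compound list

1 | ethyl (2E)-3-methyl-4-oxobut-2-enoate | CCOC(=O)/C=C(\C)C=O | starting material
2 | ethyl (2E)-4-hydroxy-3-methylhexa-2,5-dienoate (racemate) | CCOC(=O)/C=C(\C)C(O)C=C | intermediate
3 | ethyl (2E,4S)-4-hydroxy-3-methylhexa-2,5-dienoate | CCOC(=O)/C=C(\C)[C@@H](O)C=C | intermediate
4 | ethyl (2E,4S)-4-[(tert-butyldimethylsilyl)oxy]-3-methylhexa-2,5-dienoate | CCOC(=O)/C=C(\C)[C@@H](O[Si](C)(C)C(C)(C)C)C=C | intermediate
5 | (2E,4S)-4-[(tert-butyldimethylsilyl)oxy]-3-methylhexa-2,5-dien-1-ol | OC/C=C(\C)[C@@H](O[Si](C)(C)C(C)(C)C)C=C | intermediate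
6 | [(2R,3S)-3-{(1S)-1-[(tert-butyldimethylsilyl)oxy]prop-2-en-1-yl}-3-methyloxiran-2-yl]methanol | OC[C@H]1O[C@]1(C)[C@@H](O[Si](C)(C)C(C)(C)C)C=C | intermediate
7 | (2S,3S)-3-{(1S)-1-[(tert-butyldimethylsilyl)oxy]prop-2-en-1-yl}-3-methyloxirane-2-carbaldehyde | O=C[C@H]1O[C@]1(C)[C@@H](O[Si](C)(C)C(C)(C)C)C=C | intermediate
8 | (4R)-2,2-dimethyl-1,3-dioxolane-4-carbaldehyde | O=C[C@H]1COC(C)(C)O1 | starting material
9 | ethyl prop-2-enoate | C=CC(=O)OCC | starting material
10 | ethyl 2-{[(4R)-2,2-dimethyl-1,3-dioxolan-4-yl](hydroxy)methyl}prop-2-enoate (both carbinol epimers) | CCOC(=O)C(=C)C(O)[C@H]1COC(C)(C)O1 | intermediate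
11 | ethyl (2Z)-2-(bromomethyl)-3-[(4S)-2,2-dimethyl-1,3-dioxolan-4-yl]prop-2-enoate | CCOC(=O)/C(CBr)=C/[C@H]1COC(C)(C)O1 | intermediate
12 | ethyl (3S,4R)-3-[(4S)-2,2-dimethyl-1,3-dioxolan-4-yl]-4-hydroxy-2-methylidene-4-Ox-butanoate | C=C[C@H](O[Si](C)(C)C(C)(C)C)[C@@]1(C)O[C@@H]1[C@H](O)[C@H](C(=C)C(=O)OCC)[C@H]2COC(C)(C)O2 | intermediate
13 | ethyl (3R,4S)-3-[(4S)-2,2-dimethyl-1,3-dioxolan-4-yl]-2-methylidene-4-[(4-nitrobenzoyl)oxy]-4-Ox-butanoate | C=C[C@H](O[Si](C)(C)C(C)(C)C)[C@@]1(C)O[C@@H]1[C@@H](OC(=O)c1ccc(cc1)[N+](=O)[O-])[C@H](C(=C)C(=O)OCC)[C@H]2COC(C)(C)O2 | intermediate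
14 | (3S,4S)-3-[(4S)-2,2-dimethyl-1,3-dioxolan-4-yl]-4-hydroxy-2-methylidene-4-Ox-butanoic acid | C=C[C@H](O[Si](C)(C)C(C)(C)C)[C@@]1(C)O[C@@H]1[C@@H](O)[C@H](C(=C)C(=O)O)[C@H]2COC(C)(C)O2 | intermediate
15 | (4R,5S)-4-[(4S)-2,2-dimethyl-1,3-dioxolan-4-yl]-3-methylidene-5-Ox-oxolan-2-one | C=C1C(=O)O[C@H]([C@H]2O[C@]2(C)[C@@H](O[Si](C)(C)C(C)(C)C)C=C)[C@H]1[C@H]3COC(C)(C)O3 | intermediate
16 | (4R,5S)-4-[(1S)-1,2-dihydroxyethyl]-3-methylidene-5-Ox-oxolan-2-one | C=C1C(=O)O[C@H]([C@H]2O[C@]2(C)[C@@H](O[Si](C)(C)C(C)(C)C)C=C)[C@H]1[C@H](O)CO | intermediate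
17 | (4R,5S)-4-{(1S)-1-hydroxy-2-[(triethylsilyl)oxy]ethyl}-3-methylidene-5-Ox-oxolan-2-one | C=C1C(=O)O[C@H]([C@H]2O[C@]2(C)[C@@H](O[Si](C)(C)C(C)(C)C)C=C)[C@H]1[C@H](O)CO[Si](CC)(CC)CC | intermediate
18 | (2Z)-2-methylbut-2-enoic acid (angelic acid) | C/C=C(/C)C(=O)O | starting material
19 | (2Z)-2-methylbut-2-en-1-ol | C/C=C(/C)CO | intermediate
20 | [(2R,3S)-2,3-dimethyloxiran-2-yl]methanol | OC[C@@]1(C)O[C@H]1C | intermediate
21 | (2S,3S)-2,3-dimethyloxirane-2-carboxylic acid | OC(=O)[C@@]1(C)O[C@H]1C | intermediate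
22 | (2S,3S)-2,3-dimethyloxirane-2-carboxylic 2,4,6-trichlorobenzoic anhydride | O=C(OC(=O)c1c(Cl)cc(Cl)cc1Cl)[C@@]2(C)O[C@H]2C | intermediate
23 | (1S)-1-[(2S,3R)-4-methylidene-5-oxo-2-Ox-oxolan-3-yl]-2-[(triethylsilyl)oxy]ethyl (2S,3S)-2,3-dimethyloxirane-2-carboxylate | C=C1C(=O)O[C@H]([C@H]2O[C@]2(C)[C@@H](O[Si](C)(C)C(C)(C)C)C=C)[C@H]1[C@H](OC(=O)[C@@]2(C)O[C@H]2C)CO[Si](CC)(CC)CC | intermediate
24 | (1S)-1-[(2S,3S)-4-methylidene-5-oxo-2-Ox-oxolan-3-yl]-2-oxoethyl (2S,3S)-2,3-dimethyloxirane-2-carboxylate | C=C1C(=O)O[C@H]([C@H]2O[C@]2(C)[C@@H](O[Si](C)(C)C(C)(C)C)C=C)[C@H]1[C@H](OC(=O)[C@@]2(C)O[C@H]2C)C=O | intermediate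
25 | methyl (triphenyl-λ5-phosphanylidene)acetate | COC(=O)C=P(c1ccccc1)(c1ccccc1)c1ccccc1 | starting material
26 | (1-bromo-2-methoxy-2-oxoethyl)triphenylphosphonium bromide | COC(=O)C(Br)[P+](c1ccccc1)(c1ccccc1)c1ccccc1.[Br-] | intermediate
27 | methyl bromo(triphenyl-λ5-phosphanylidene)acetate | COC(=O)C(Br)=P(c1ccccc1)(c1ccccc1)c1ccccc1 | intermediate
28 | methyl (2Z,4S)-2-bromo-4-(EpAng-oxy)-4-[(2S,3R)-4-methylidene-5-oxo-2-Ox-oxolan-3-yl]but-2-enoate | C=C1C(=O)O[C@H]([C@H]2O[C@]2(C)[C@@H](O[Si](C)(C)C(C)(C)C)C=C)[C@H]1[C@H](OC(=O)[C@@]2(C)O[C@H]2C)/C=C(\Br)C(=O)OC | intermediate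
29 | methyl (2E,4R)-2-ethenyl-4-(EpAng-oxy)-4-[(2S,3R)-4-methylidene-5-oxo-2-Ox-oxolan-3-yl]but-2-enoate | C=C1C(=O)O[C@H]([C@H]2O[C@]2(C)[C@@H](O[Si](C)(C)C(C)(C)C)C=C)[C@H]1[C@H](OC(=O)[C@@]2(C)O[C@H]2C)/C=C(\C=C)C(=O)OC | intermediate
30 | methyl (1Z,3S,4S,5R,6S,7R,8R,9E)-3-(TBS-oxy)-8-(EpAng-oxy)-4,5-epoxygermacra-1,9,11(13)-trien-12,6-olid-14-oate | C=C1C(=O)O[C@H]2[C@H]1[C@H](OC(=O)[C@@]1(C)O[C@H]1C)/C=C(C(=O)OC)\C=C/[C@H](O[Si](C)(C)C(C)(C)C)[C@@]1(C)O[C@H]21 | intermediate
31 | methyl (1(10)E,2R,3S,4S,5R,6S,7S,8S,9S)-3-(TBS-oxy)-8-(EpAng-oxy)-4,5-epoxy-2,9-epidioxygermacra-1(10),11(13)-dien-12,6-olid-14-oate | C=C1C(=O)O[C@H]2[C@H]1[C@H](OC(=O)[C@@]1(C)O[C@H]1C)[C@H]3OO[C@H](C=C3C(=O)OC)[C@H](O[Si](C)(C)C(C)(C)C)[C@@]1(C)O[C@H]21 | intermediate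
32 | methyl (1(10)E,2R,3S,4R,5R,6S,7S,8S,9S)-8-(EpAng-oxy)-4,5-epoxy-2,9-epidioxy-3-hydroxygermacra-1(10),11(13)-dien-12,6-olid-14-oate | C=C1C(=O)O[C@H]2[C@H]1[C@H](OC(=O)[C@@]1(C)O[C@H]1C)[C@H]3OO[C@H](C=C3C(=O)OC)[C@H](O)[C@@]1(C)O[C@H]21 | intermediate
33 | methyl (1(10)E,2R,3S,4S,5R,6S,7S,8S,9S)-8-(EpAng-oxy)-4,5-epoxy-2,9-epidioxy-3-[(methanesulfonyl)oxy]germacra-1(10),11(13)-dien-12,6-olid-14-oate | C=C1C(=O)O[C@H]2[C@H]1[C@H](OC(=O)[C@@]1(C)O[C@H]1C)[C@H]3OO[C@H](C=C3C(=O)OC)[C@H](OS(C)(=O)=O)[C@@]1(C)O[C@H]21 | intermediate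
34 | methyl (1(10)E,2R,3S,4S,5R,6S,7R,8S,9S)-8-(EpAng-oxy)-4,5-epoxy-2,9-dihydroxy-3-[(methanesulfonyl)oxy]germacra-1(10),11(13)-dien-12,6-olid-14-oate | C=C1C(=O)O[C@H]2[C@H]1[C@H](OC(=O)[C@@]1(C)O[C@H]1C)[C@@H](O)/C(C(=O)OC)=C\[C@@H](O)[C@H](OS(C)(=O)=O)[C@@]1(C)O[C@H]21 | intermediate
35 | methyl (1(10)E,2R,3R,4S,5R,6S,7R,8S,9S)-8-(EpAng-oxy)-2,3:4,5-diepoxy-9-hydroxygermacra-1(10),11(13)-dien-12,6-olid-14-oate | C=C1C(=O)O[C@H]2[C@H]1[C@H](OC(=O)[C@@]1(C)O[C@H]1C)[C@@H](O)/C(C(=O)OC)=C\[C@H]1O[C@H]1[C@@]1(C)O[C@H]21 | intermediate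
36 | methyl (1(10)E,2R,3R,4S,5R,6S,7R,8S,9S)-9-acetoxy-8-(EpAng-oxy)-2,3:4,5-diepoxygermacra-1(10),11(13)-dien-12,6-olid-14-oate | C=C1C(=O)O[C@H]2[C@H]1[C@H](OC(=O)[C@@]1(C)O[C@H]1C)[C@@H](OC(C)=O)/C(C(=O)OC)=C\[C@H]1O[C@H]1[C@@]1(C)O[C@H]21 | target

## Step count and least certain steps

Total step count: 28. Longest linear sequence: 22 steps (steps 1–6, 9–13, 17, 18, 20–28). The acid branch (steps 14–16), the bromide branch (steps 7, 8) and the ylide (step 19) are side sequences.

**Step 23 (key step).** The most likely failure is a lack of reactivity: the cis,cis-diene of a ten-membered ring is twisted away from the planar s-cis geometry and carries an ester, so the cycloaddition may be slow enough for ene-type oxygenation or photodegradation to take over. Insufficient face selectivity is the second concern. The fallback introduces the two oxygens stepwise through a vinyl epoxide and sets out from 30. Dimethyldioxirane should epoxidize the C1=C2 bond, the less electron-poor of the diene, on the same open face and give the cis-1,2-epoxide F1. HF·pyridine frees the C3 hydroxyl to give the epoxy alcohol F2, which is no longer allylic at C3 and is mesylated to the epoxy mesylate F3. Zerovalent palladium (Pd(PPh3)4) with acetic acid opens the vinyl epoxide through a π-allyl complex and delivers acetate to C9 anti to the metal, that is cis to O2, giving the hydroxy acetate F4. DBU then closes the C2–C3 epoxide, and the fallback comes back to the route at 36.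

**Step 9 (Barbier allylation).** The most likely failure is erosion of facial selectivity at the aldehyde: chelation of indium between the aldehyde and epoxide oxygens can compete with the Felkin–Anh mode and lead to the C6 epimer of 12 through an anti transition state. The fallback sets the C6 carbinol by reduction instead of addition and sets out from 12 as obtained (mixed with its C6 epimer). Dess–Martin oxidation gives the epoxy ketone F5, and Zn(BH4)2 reduces it through the chelate between the epoxide and carbonyl oxygens, which is known to give the erythro epoxy alcohol; the fallback comes back at 12.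

**Step 10 (Mitsunobu inversion).** The most likely failure is elimination toward C6=C7 or substitution with retention through an acyloxyphosphonium ion, because the C6 carbinol lies between an epoxide and a branched carbon. The fallback uses neighbouring-group displacement and sets out from 12. Mesylation (MsCl, Et3N) gives the mesylate F6; on heating in toluene with 2,6-lutidine the ester carbonyl oxygen displaces the mesylate in a 5-exo closure with inversion, and the resulting alkoxy-oxolanylium ion loses its ethyl group to mesylate. This gives the trans lactone directly and comes back at 15.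

**Step 22 (ring-closing metathesis).** The most likely failures are closure to the ring-trans C1=C2 isomer and intermolecular metathesis to open-chain dimers, since a strained ring must form from a conjugated ruthenium vinylcarbene. The fallback sets the olefin geometry photochemically and sets out from 29. The metathesis is run under equilibrating conditions, and if it delivers the 1E isomer F7, this is isomerized by triplet-sensitized irradiation (thioxanthone, 365 nm), a known way to move conjugated dienes toward the less conjugated cis form; the fallback comes back at 30.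

**Step 25 (mesylation on the peroxide).** The most likely failure is base-induced Kornblum–DeLaMare cleavage of the dioxine during sulfonylation, by deprotonation at C2, which is γ to the ester. The fallback reduces the peroxide before any base is used and sets out from 31. Thiourea gives the ene-diol F8; 2,2-dimethoxypropane with PPTS ties the cis-1,4-diol up as the seven-membered isopropylidene acetal F9; HF·pyridine then frees the C3 alcohol F10, which is mesylated (MsCl, Et3N) to the acetal mesylate F11. Mild aqueous acetic acid removes the acetal, and the fallback comes back at 34.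

## Further compounds

F1 | step 23 | methyl (1R,2R,3S,4S,5R,6S,7R,8R,9E)-3-(TBS-oxy)-8-(EpAng-oxy)-1,2:4,5-diepoxygermacra-9,11(13)-dien-12,6-olid-14-oate | C=C1C(=O)O[C@H]2[C@H]1[C@H](OC(=O)[C@@]1(C)O[C@H]1C)/C=C(C(=O)OC)\[C@H]1O[C@H]1[C@H](O[Si](C)(C)C(C)(C)C)[C@@]1(C)O[C@H]21
F2 | step 23 | methyl (1R,2S,3S,4R,5R,6S,7R,8R,9E)-8-(EpAng-oxy)-1,2:4,5-diepoxy-3-hydroxygermacra-9,11(13)-dien-12,6-olid-14-oate | C=C1C(=O)O[C@H]2[C@H]1[C@H](OC(=O)[C@@]1(C)O[C@H]1C)/C=C(C(=O)OC)\[C@H]1O[C@H]1[C@H](O)[C@@]1(C)O[C@H]21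
F3 | step 23 | methyl (1R,2R,3S,4S,5R,6S,7R,8R,9E)-8-(EpAng-oxy)-1,2:4,5-diepoxy-3-[(methanesulfonyl)oxy]germacra-9,11(13)-dien-12,6-olid-14-oate | C=C1C(=O)O[C@H]2[C@H]1[C@H](OC(=O)[C@@]1(C)O[C@H]1C)/C=C(C(=O)OC)\[C@H]1O[C@H]1[C@H](OS(C)(=O)=O)[C@@]1(C)O[C@H]21
F4 | step 23 | methyl (1(10)E,2R,3S,4S,5R,6S,7R,8S,9S)-9-acetoxy-8-(EpAng-oxy)-4,5-epoxy-2-hydroxy-3-[(methanesulfonyl)oxy]germacra-1(10),11(13)-dien-12,6-olid-14-oate | C=C1C(=O)O[C@H]2[C@H]1[C@H](OC(=O)[C@@]1(C)O[C@H]1C)[C@@H](OC(C)=O)/C(C(=O)OC)=C\[C@@H](O)[C@H](OS(C)(=O)=O)[C@@]1(C)O[C@H]21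
F5 | step 9 | ethyl (3R)-3-[(4S)-2,2-dimethyl-1,3-dioxolan-4-yl]-2-methylidene-4-oxo-4-[(2S,3S)-3-{(1S)-1-[(tert-butyldimethylsilyl)oxy]prop-2-en-1-yl}-3-methyloxiran-2-yl]butanoate | C=C[C@H](O[Si](C)(C)C(C)(C)C)[C@@]1(C)O[C@@H]1C(=O)[C@H](C(=C)C(=O)OCC)[C@H]2COC(C)(C)O2
F6 | step 10 | ethyl (3R,4R)-3-[(4S)-2,2-dimethyl-1,3-dioxolan-4-yl]-4-[(methanesulfonyl)oxy]-2-methylidene-4-Ox-butanoate | C=C[C@H](O[Si](C)(C)C(C)(C)C)[C@@]1(C)O[C@@H]1[C@H](OS(C)(=O)=O)[C@H](C(=C)C(=O)OCC)[C@H]2COC(C)(C)O2
F7 | step 22 | methyl (1E,3S,4S,5R,6S,7R,8R,9E)-3-(TBS-oxy)-8-(EpAng-oxy)-4,5-epoxygermacra-1,9,11(13)-trien-12,6-olid-14-oate | C=C1C(=O)O[C@H]2[C@H]1[C@H](OC(=O)[C@@]1(C)O[C@H]1C)/C=C(C(=O)OC)\C=C\[C@H](O[Si](C)(C)C(C)(C)C)[C@@]1(C)O[C@H]21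
F8 | step 25 | methyl (1(10)E,2R,3S,4S,5R,6S,7R,8S,9S)-3-(TBS-oxy)-8-(EpAng-oxy)-4,5-epoxy-2,9-dihydroxygermacra-1(10),11(13)-dien-12,6-olid-14-oate | C=C1C(=O)O[C@H]2[C@H]1[C@H](OC(=O)[C@@]1(C)O[C@H]1C)[C@@H](O)/C(C(=O)OC)=C\[C@@H](O)[C@H](O[Si](C)(C)C(C)(C)C)[C@@]1(C)O[C@H]21
F9 | step 25 | methyl (1(10)E,2R,3S,4S,5R,6S,7R,8S,9S)-3-(TBS-oxy)-8-(EpAng-oxy)-4,5-epoxy-2,9-(isopropylidenedioxy)germacra-1(10),11(13)-dien-12,6-olid-14-oate | C=C1C(=O)O[C@H]2[C@H]1[C@H](OC(=O)[C@@]1(C)O[C@H]1C)[C@H]3OC(C)(C)O[C@H](C=C3C(=O)OC)[C@H](O[Si](C)(C)C(C)(C)C)[C@@]1(C)O[C@H]21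
F10 | step 25 | methyl (1(10)E,2R,3S,4R,5R,6S,7R,8S,9S)-8-(EpAng-oxy)-4,5-epoxy-3-hydroxy-2,9-(isopropylidenedioxy)germacra-1(10),11(13)-dien-12,6-olid-14-oate | C=C1C(=O)O[C@H]2[C@H]1[C@H](OC(=O)[C@@]1(C)O[C@H]1C)[C@H]3OC(C)(C)O[C@H](C=C3C(=O)OC)[C@H](O)[C@@]1(C)O[C@H]21
F11 | step 25 | methyl (1(10)E,2R,3S,4S,5R,6S,7R,8S,9S)-8-(EpAng-oxy)-4,5-epoxy-2,9-(isopropylidenedioxy)-3-[(methanesulfonyl)oxy]germacra-1(10),11(13)-dien-12,6-olid-14-oate | C=C1C(=O)O[C@H]2[C@H]1[C@H](OC(=O)[C@@]1(C)O[C@H]1C)[C@H]3OC(C)(C)O[C@H](C=C3C(=O)OC)[C@H](OS(C)(=O)=O)[C@@]1(C)O[C@H]21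
A1 | alternative 1 | methyl 7-[3-(TBS-oxy)prop-1-en-2-yl]-8-[(4-methoxybenzyl)oxy]-4-methyl-9-oxo-6-[(triethylsilyl)oxy]cyclodeca-1(10),2,4-triene-10-carboxylate (target numbering; ring-cis 1(10) and 2, 4E) | O=C1/C(C(=O)OC)=C\C=C/C(C)=C/[C@@H](O[Si](CC)(CC)CC)[C@H](C(=C)CO[Si](C)(C)C(C)(C)C)[C@@H]1OCc1ccc(OC)cc1
A2 | alternative 2 | 2,3-deoxy analogue of 36: methyl 9-acetoxy-8-(EpAng-oxy)-4,5-epoxygermacra-1(10),2,11(13)-trien-12,6-olid-14-oate (ring-cis 1(10) and 2) | C=C1C(=O)O[C@H]2[C@H]1[C@H](OC(=O)[C@@]1(C)O[C@H]1C)[C@@H](OC(C)=O)/C(C(=O)OC)=C\C=C/[C@@]1(C)O[C@H]21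
A3 | alternative 3 | methyl 9-acetoxy-8-(TBS-oxy)germacra-1(10),2,4,11(13)-tetraen-12,6-olid-14-oate (ring-cis 1(10) and 2, 4E) | C=C1C(=O)O[C@@H]2/C=C(C)/C=C\C=C(C(=O)OC)/[C@H](OC(C)=O)[C@@H](O[Si](C)(C)C(C)(C)C)[C@@H]12
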